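In the early hours of the two earlier runs, target runs well ahead of isomer of the product A, and two chemists read this differently for a flask with a larger charge of substrate.

| flask | substrate | remark | time |
|---|---|---|---|
| summer | 0.050 M | run made earlier |  |
| noon | 0.075 M | run made earlier |  |
| flask | 0.10 M |  | 40 h |

| run | time / h | target / % | isomer of the product A / % | substrate / % |
|---|---|---|---|---|
| summer | 1.33 | 2 | 0 | 69 |
| summer | 4.00 | 12 | 6 | 36 |
| summer | 6.00 | 15 | 1 | 24 |
| summer | 10.0 | 22 | 7 | 7 |
| summer | 15.0 | 24 | 8 | 4 |
| summer | 20.0 | 24 | 12 | 1 |
| summer | 25.0 | 31 | 16 | 3 |
| noon | 1.33 | 5 | 0 | 69 |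
| noon | 4.00 | 12 | 0 | 35 |
| noon | 6.00 | 15 | 0 | 19 |
| noon | 10.0 | 18 | 6 | 13 |
| noon | 15.0 | 24 | 12 | 2 |
| noon | 20.0 | 21 | 12 | 3 |
| noon | 25.0 | 22 | 15 | 0 |

(scatter of a reading: 2 percentage points)

- the numbers in the tables scatter with a standard deviation of 2 percentage points
- a reading or a percentage of target counts all its forms, free or not
- a reading of substrate is of its free form alone

- share of target in target plus isomer of the product A at 1.0 h
- share of target in target plus isomer of the product A at 40 h

The first chemist, who made the forecast, takes target as the parent of that isomer: “The isomer shows a clear lag”. The forecast for the flask is 98% at 1.0 h and 51% at 40 h.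

The second chemist, whose reckoning this is, takes both as born side by side in a fixed proportion, and works in powers of ten. Over the six readings up to 6.00 h in the summer and noon runs, the target percentages sum to 61.0% and those of that isomer to 7.00%. Their ratio, a selectivity factor, is 8.71, and its base-ten logarithm, the early split, is 0.940. That puts the flask at 89.7% at 1.0 h, lower than the forecast. But the isomer sum carries a scatter of about 4.9 percentage points, so the readings do not choose between the two views. Against her, the same logarithm from the two runs at 25.0 h reads 0.233, lower than the early split, so she offers no number for 40 h.

The flask gives 91.5% at 1.0 h and 49.3% at 40 h: the forecast is too high early and right within the tolerance late.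

    substrate → intermediate (k = 0.00300 min⁻¹)
    intermediate ⇌ target (K = 0.780, k = 0.00380 min⁻¹)
    intermediate ⇌ isomer of the product A (K = 170, k = 3.20 × 10⁻⁴ min⁻¹)
    substrate ⇌ dormant form (K = 4.80, k = 0.00130 min⁻¹)
    substrate + target ⇌ idle adduct, settled at all times (K = 5.70 M⁻¹)
    target ⇌ isomer of the product B (K = 0.570, k = 0.00210 min⁻¹)

The logarithm at 1.0 h is 1.03 in the flask and 1.04 in the neighbour with 0.17 M substrate, beside the early split of 0.940. The side-by-side view holds at that early time, and the scheme gives the chain from target to the isomer a late route, back through intermediate. Intermediate and free target relax into each other, both ways together, with a half-life of 1.33 h by that step alone, longer than 1.0 h. That half-life is short against 40 h. In the flask, backward turnover on that step is 87% of the forward one, and target and the isomer stand level at 39.0 h.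

Readings and results were computed on assumed constants; the scatter is artificial.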